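The cis-4,5-epoxide (germacrane numbering) is read as a masked (Z)-C4=C5 olefin, so the ten-membered carbocycle is disconnected at C4–C5. Ring-closing metathesis of a triene in which the planar butenolide (O–C6–C7=C11–C12) already holds C5 (a vinyl group on C6) and the C8 chain gauche should close the cyclodecene and fix the Z geometry in one operation. The C8 hydroxyl, held over one olefin face by the same butenolide, then delivers the epoxide oxygen. The precursor, a γ-vinyl butenolide with an isopropenyl-terminated C8–C3 chain, comes from an L-glutamic acid-derived lactone template (C8, C10, C1), a chelation-controlled γ-silyloxyallylation (C6) and an intramolecular Horner–Wadsworth–Emmons reaction.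

Key step: step 16

Remark: atoms carry germacrane numbers (C1 carbinol, C4/C5 epoxide, C6 lactone carbinol, C7=C11 butenolide olefin, C8 ester carbinol, C10 methyl-bearing methine, C12 lactone carbonyl, C13 acetoxymethyl carbon); lactone 1 and phosphonoacrylate 17 are assumed to be catalogue compounds.

Step 1
Reactants: 1 (S)-5-[(trityloxy)methyl]dihydrofuran-2(3H)-one
Product: 2 (3R,5S)-3-methyl-5-[(trityloxy)methyl]dihydrofuran-2(3H)-one
Conditions: LiN(i-Pr)2, THF, −78 °C; then MeI, −78 °C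
Reagents that add atoms: iodomethane CI
Why: Alkylation of the lactone lithium enolate should occur on the face anti to the bulky trityloxymethyl group (1,3-induction across the ring) and give the trans lactone, which sets C10 relative to C8.

Step 2
Reactants: 2 (3R,5S)-3-methyl-5-[(trityloxy)methyl]dihydrofuran-2(3H)-one; 3 4-bromo-2-methylbut-1-ene
Product: 5 (6R,8S)-8-hydroxy-2,6-dimethyl-9-(trityloxy)non-1-en-5-one, via 3-methylbut-3-enyllithium 4 (not isolated)
Conditions: 3, Li metal, Et2O, 0 °C; then 2, THF, −78 °C; aq. NH4Cl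
Reagents that add atoms: none
Why: Nucleophilic acyl addition of the alkyllithium to the lactone should stop at the lithium hemiketalate at −78 °C and give the γ-hydroxy ketone on work-up without touching C10.

Step 3
Reactants: 5 (6R,8S)-8-hydroxy-2,6-dimethyl-9-(trityloxy)non-1-en-5-one
Product: 6 (5S,6R,8S)-2,6-dimethyl-9-(trityloxy)non-1-ene-5,8-diol
Conditions: LiBH(s-Bu)3, THF, −78 °C; aq. NH4Cl
Reagents that add atoms: none
Why: Felkin–Anh attack of the bulky hydride anti to the C9 chain of the α-methyl ketone should set C1 anti to the C10 methyl group.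

Step 4
Reactants: 6 (5S,6R,8S)-2,6-dimethyl-9-(trityloxy)non-1-ene-5,8-diol
Product: 8 (2R,3S)-1-[(4S)-2-(4-methoxyphenyl)-1,3-dioxolan-4-yl]-2,6-dimethylhept-6-en-3-ol, via (2S,4R,5S)-4,8-dimethylnon-8-ene-1,2,5-triol 7 (not isolated)
Conditions: CSA (cat.), MeOH/CH2Cl2, rt; concentrate; then 4-MeOC6H4CH(OMe)2, CSA (cat.), CH2Cl2, rt
Reagents that add atoms: 4-methoxybenzaldehyde dimethyl acetal COc1ccc(C(OC)OC)cc1
Why: Acid methanolysis of the trityl ether followed by thermodynamic transacetalisation should engage the terminal 1,2-diol as the five-membered dioxolane and leave the C1 hydroxyl free, the acetal carbon forming as an epimer mixture that disappears in step 6.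

Step 5
Reactants: 8 (2R,3S)-1-[(4S)-2-(4-methoxyphenyl)-1,3-dioxolan-4-yl]-2,6-dimethylhept-6-en-3-ol
Product: 9 triisopropyl({(2R,3S)-1-[(4S)-2-(4-methoxyphenyl)-1,3-dioxolan-4-yl]-2,6-dimethylhept-6-en-3-yl}oxy)silane
Conditions: i-Pr3SiOTf, 2,6-lutidine, CH2Cl2, −78 → 0 °C
Reagents that add atoms: triisopropylsilyl trifluoromethanesulfonate CC(C)[Si](OS(=O)(=O)C(F)(F)F)(C(C)C)C(C)C
Why: Silylation with the silyl triflate should protect the hindered C1 alcohol as a triisopropylsilyl ether robust enough to last to the final step.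

Step 6
Reactants: 9 triisopropyl({(2R,3S)-1-[(4S)-2-(4-methoxyphenyl)-1,3-dioxolan-4-yl]-2,6-dimethylhept-6-en-3-yl}oxy)silane
Product: 10 (2S,4R,5S)-2-[(4-methoxybenzyl)oxy]-4,8-dimethyl-5-[(triisopropylsilyl)oxy]non-8-en-1-ol
Conditions: i-Bu2AlH, CH2Cl2, −78 → 0 °C; aq. potassium sodium tartrate
Reagents that add atoms: none
Why: Aluminium should bind the less hindered primary acetal oxygen, so that reductive opening of the 4-methoxybenzylidene acetal leaves the 4-methoxybenzyl group on the secondary C8 oxygen and frees the primary alcohol.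

Step 7
Reactants: 10 (2S,4R,5S)-2-[(4-methoxybenzyl)oxy]-4,8-dimethyl-5-[(triisopropylsilyl)oxy]non-8-en-1-ol
Product: 11 (2S,4R,5S)-2-[(4-methoxybenzyl)oxy]-4,8-dimethyl-5-[(triisopropylsilyl)oxy]non-8-enal
Conditions: Dess–Martin periodinane, NaHCO3, CH2Cl2, 0 °C → rt
Reagents that add atoms: none
Why: Dess–Martin oxidation under buffered, non-basic conditions should give the α-alkoxy aldehyde without epimerising C8.

Step 8
Reactants: 12 (allyloxy)(tert-butyl)dimethylsilane
Product: 13 (Z)-tert-butyldimethyl{[3-(tributylstannyl)prop-1-en-1-yl]oxy}silane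
Conditions: s-BuLi, THF/HMPA, −78 °C; then Bu3SnCl
Reagents that add atoms: tributyltin chloride CCCC[Sn](Cl)(CCCC)CCCC
Why: Deprotonation of the allyl silyl ether should give the chelated (Z)-oxyallyllithium, which is stannylated at the γ-carbon to give the (Z)-γ-silyloxyallylstannane.

Step 9
Reactants: 11 (2S,4R,5S)-2-[(4-methoxybenzyl)oxy]-4,8-dimethyl-5-[(triisopropylsilyl)oxy]non-8-enal; 13 (Z)-tert-butyldimethyl{[3-(tributylstannyl)prop-1-en-1-yl]oxy}silane
Product: 14 (5S,6R,8S,9R,10R)-10-[(tert-butyldimethylsilyl)oxy]-8-[(4-methoxybenzyl)oxy]-2,6-dimethyl-5-[(triisopropylsilyl)oxy]dodeca-1,11-dien-9-ol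
Conditions: MgBr2·OEt2, CH2Cl2, −25 °C
Reagents that add atoms: none
Why: MgBr2 should chelate the aldehyde oxygen and the α-(4-methoxybenzyl)oxy group (Cram chelate) while the γ-silyloxyallylstannane adds through an open transition state, giving the syn,syn adduct and so setting C6 by substrate control.

Step 10
Reactants: 14 (5S,6R,8S,9R,10R)-10-[(tert-butyldimethylsilyl)oxy]-8-[(4-methoxybenzyl)oxy]-2,6-dimethyl-5-[(triisopropylsilyl)oxy]dodeca-1,11-dien-9-ol
Product: 15 (5S,6R,8S,10R)-10-[(tert-butyldimethylsilyl)oxy]-8-[(4-methoxybenzyl)oxy]-2,6-dimethyl-5-[(triisopropylsilyl)oxy]dodeca-1,11-dien-9-one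
Conditions: Dess–Martin periodinane, NaHCO3, CH2Cl2, rt
Reagents that add atoms: none
Why: Neutral Dess–Martin oxidation of the C7 carbinol should give the α,α'-dioxygenated ketone without enolising C6 or C8.

Step 11
Reactants: 15 (5S,6R,8S,10R)-10-[(tert-butyldimethylsilyl)oxy]-8-[(4-methoxybenzyl)oxy]-2,6-dimethyl-5-[(triisopropylsilyl)oxy]dodeca-1,11-dien-9-one
Product: 16 (5S,6R,8S,10R)-10-hydroxy-8-[(4-methoxybenzyl)oxy]-2,6-dimethyl-5-[(triisopropylsilyl)oxy]dodeca-1,11-dien-9-one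
Conditions: HF·pyridine, pyridine, THF, 0 °C
Reagents that add atoms: none
Why: Buffered HF·pyridine should cleave the activated α-keto allylic tert-butyldimethylsilyl ether much faster than the hindered triisopropylsilyl ether, and its non-basic medium avoids enolisation of the β,γ-unsaturated ketone.

Step 12
Reactants: 17 ethyl 2-(diethoxyphosphoryl)acrylate; 18 (4-methoxyphenyl)methanol
Product: 19 ethyl 2-(diethoxyphosphoryl)-3-[(4-methoxybenzyl)oxy]propanoate
Conditions: DBU (cat.), CH2Cl2, rt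
Reagents that add atoms: none
Why: Base-catalysed oxa-Michael addition of the benzylic alcohol to the doubly activated phosphonoacrylate should give the 3-alkoxy-2-phosphonopropanoate.

Step 13
Reactants: 19 ethyl 2-(diethoxyphosphoryl)-3-[(4-methoxybenzyl)oxy]propanoate
Product: 20 2-(diethoxyphosphoryl)-3-[(4-methoxybenzyl)oxy]propanoic acid
Conditions: LiOH, THF/H2O, 0 °C; then 1 M HCl
Reagents that add atoms: lithium hydroxide [Li+].[OH-]
Why: Cold saponification of the activated carboxylic ester should leave the phosphonate diester intact and give the acid after acidification.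

Step 14
Reactants: 16 (5S,6R,8S,10R)-10-hydroxy-8-[(4-methoxybenzyl)oxy]-2,6-dimethyl-5-[(triisopropylsilyl)oxy]dodeca-1,11-dien-9-one; 20 2-(diethoxyphosphoryl)-3-[(4-methoxybenzyl)oxy]propanoic acid
Product: 21 (3R,5S,7R,8S)-5-[(4-methoxybenzyl)oxy]-7,11-dimethyl-4-oxo-8-[(triisopropylsilyl)oxy]dodeca-1,11-dien-3-yl 2-(diethoxyphosphoryl)-3-[(4-methoxybenzyl)oxy]propanoate
Conditions: EDC·HCl, DMAP (cat.), CH2Cl2, 0 °C
Reagents that add atoms: none
Why: Carbodiimide (Steglich) esterification should acylate the C6 hydroxyl of the α-ketol under mild conditions and place the phosphonate within reach of the C7 ketone.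

Step 15
Reactants: 21 (3R,5S,7R,8S)-5-[(4-methoxybenzyl)oxy]-7,11-dimethyl-4-oxo-8-[(triisopropylsilyl)oxy]dodeca-1,11-dien-3-yl 2-(diethoxyphosphoryl)-3-[(4-methoxybenzyl)oxy]propanoate
Product: 22 (5R)-3-{[(4-methoxybenzyl)oxy]methyl}-4-{(1S,3R,4S)-1-[(4-methoxybenzyl)oxy]-3,7-dimethyl-4-[(triisopropylsilyl)oxy]oct-7-en-1-yl}-5-vinylfuran-2(5H)-one
Conditions: LiCl, i-Pr2NEt, MeCN, 0 °C → rt
Reagents that add atoms: none
Why: Intramolecular Horner–Wadsworth–Emmons olefination of the lithium-chelated phosphonate onto the C7 ketone should close the five-membered lactone, the ester tether forcing C12 cis to C6 in the tetrasubstituted C7=C11 olefin while the weak amine base spares the C6 stereocentre.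

Step 16
Reactants: 22 (5R)-3-{[(4-methoxybenzyl)oxy]methyl}-4-{(1S,3R,4S)-1-[(4-methoxybenzyl)oxy]-3,7-dimethyl-4-[(triisopropylsilyl)oxy]oct-7-en-1-yl}-5-vinylfuran-2(5H)-one
Product: 23 (1S,4Z,6R,8S,10R)-8,13-bis[(4-methoxybenzyl)oxy]-1-[(triisopropylsilyl)oxy]germacra-4,7(11)-dien-12,6-olide
Conditions: second-generation Grubbs catalyst (H2IMes)(PCy3)Cl2Ru=CHPh (10 mol%), 1,4-benzoquinone (20 mol%), toluene (1 mM), 80 °C
Reagents that add atoms: none
Why: A ruthenium alkylidene formed at the monosubstituted C6 vinyl group engages the 1,1-disubstituted C4 isopropenyl terminus in a [2+2] cycloaddition/cycloreversion, and loss of ethylene makes the closure irreversible. The closest known reaction type is ring-closing metathesis to medium-ring trisubstituted cycloalkenes with a second-generation ruthenium carbene. The only ring closed is the ten-membered carbocycle, formed by macrocyclising olefin metathesis at C4=C5 under high dilution. No stereocentre is created; the new stereo-element, the C4=C5 geometry, is controlled by the ring, whose ruthenacyclobutane should collapse to the less strained (Z)-olefin with C3 and C6 cis, as the cis-epoxide requires. The step needs cyclisation over oligomerisation and Z over E, and the planar butenolide secures both by holding C5 and C8 gauche (about 60° around C6–C7) so that the two chain ends leave the same side of the lactone. Chemoselectivity rests on the inertness of the tetrasubstituted, electron-poor C7=C11 olefin and on the absence of the methacrylate at this stage, while 1,4-benzoquinone suppresses ruthenium hydride migration of the vinyl group.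

Step 17
Reactants: 23 (1S,4Z,6R,8S,10R)-8,13-bis[(4-methoxybenzyl)oxy]-1-[(triisopropylsilyl)oxy]germacra-4,7(11)-dien-12,6-olide
Product: 24 (1S,4Z,6R,8S,10R)-8,13-dihydroxy-1-[(triisopropylsilyl)oxy]germacra-4,7(11)-dien-12,6-olide
Conditions: DDQ, CH2Cl2/pH 7 buffer, 0 °C → rt
Reagents that add atoms: none
Why: Oxidative cleavage of both 4-methoxybenzyl ethers by DDQ in wet buffered medium should free the C8 and C13 hydroxyls and leave the silyl ether, the lactone and the olefins untouched.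

Step 18
Reactants: 24 (1S,4Z,6R,8S,10R)-8,13-dihydroxy-1-[(triisopropylsilyl)oxy]germacra-4,7(11)-dien-12,6-olide
Product: 25 (1S,4Z,6R,8S,10R)-13-acetoxy-8-hydroxy-1-[(triisopropylsilyl)oxy]germacra-4,7(11)-dien-12,6-olide
Conditions: AcCl, 2,4,6-collidine, CH2Cl2, −78 °C
Reagents that add atoms: acetyl chloride CC(Cl)=O
Why: Acetyl chloride with a hindered pyridine base at low temperature should acetylate the primary allylic C13 alcohol selectively over the hindered secondary C8 alcohol.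

Step 19
Reactants: 25 (1S,4Z,6R,8S,10R)-13-acetoxy-8-hydroxy-1-[(triisopropylsilyl)oxy]germacra-4,7(11)-dien-12,6-olide
Product: 26 (1S,4R,5S,6S,8S,10R)-13-acetoxy-4,5-epoxy-8-hydroxy-1-[(triisopropylsilyl)oxy]germacr-7(11)-en-12,6-olide
Conditions: VO(acac)2 (cat.), t-BuOOH, CH2Cl2, 0 °C → rt
Reagents that add atoms: tert-butyl hydroperoxide CC(C)(C)OO
Why: In this vanadium-catalysed hydroxyl-directed epoxidation the C8 hydroxyl, held by the butenolide over the face of the C4=C5 olefin anti to the lactone oxygen (bishomoallylic to C5), should deliver the peroxide oxygen to that face and set C4 (R) and C5 (S), the electron-poor C7=C11 olefin being inert to the electrophilic oxidant.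

Step 20
Reactants: 26 (1S,4R,5S,6S,8S,10R)-13-acetoxy-4,5-epoxy-8-hydroxy-1-[(triisopropylsilyl)oxy]germacr-7(11)-en-12,6-olide
Product: 27 (1S,4R,5S,6S,8S,10R)-13-acetoxy-4,5-epoxy-8-(methacryloyloxy)-1-[(triisopropylsilyl)oxy]germacr-7(11)-en-12,6-olide
Conditions: methacryloyl chloride, Et3N, DMAP (cat.), CH2Cl2, 0 °C
Reagents that add atoms: methacryloyl chloride C=C(C)C(Cl)=O
Why: DMAP-catalysed acylation of the C8 alcohol with the acid chloride should give the methacrylate under conditions too mild to open the epoxide or deprotonate C6.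

Step 21
Reactants: 27 (1S,4R,5S,6S,8S,10R)-13-acetoxy-4,5-epoxy-8-(methacryloyloxy)-1-[(triisopropylsilyl)oxy]germacr-7(11)-en-12,6-olide
Product: 28 (1S,4R,5S,6S,8S,10R)-13-acetoxy-4,5-epoxy-1-hydroxy-8-(methacryloyloxy)germacr-7(11)-en-12,6-olide
Conditions: HF·pyridine, pyridine, THF, 0 °C → rt
Reagents that add atoms: none
Why: Pyridine-buffered HF·pyridine should remove the triisopropylsilyl ether from C1 under conditions that a trisubstituted epoxide, the two esters and the butenolide are expected to survive, giving the target.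

Compound list
1 | (S)-5-[(trityloxy)methyl]dihydrofuran-2(3H)-one | O=C1CC[C@@H](COC(c2ccccc2)(c2ccccc2)c2ccccc2)O1 | starting material
2 | (3R,5S)-3-methyl-5-[(trityloxy)methyl]dihydrofuran-2(3H)-one | O=C1[C@H](C)C[C@@H](COC(c2ccccc2)(c2ccccc2)c2ccccc2)O1 | intermediate
3 | 4-bromo-2-methylbut-1-ene | C=C(C)CCBr | starting material
4 | 3-methylbut-3-enyllithium | [Li]CCC(C)=C | intermediate
5 | (6R,8S)-8-hydroxy-2,6-dimethyl-9-(trityloxy)non-1-en-5-one | C=C(C)CCC(=O)[C@H](C)C[C@H](O)COC(c1ccccc1)(c1ccccc1)c1ccccc1 | intermediate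
6 | (5S,6R,8S)-2,6-dimethyl-9-(trityloxy)non-1-ene-5,8-diol | C=C(C)CC[C@H](O)[C@H](C)C[C@H](O)COC(c1ccccc1)(c1ccccc1)c1ccccc1 | intermediate
7 | (2S,4R,5S)-4,8-dimethylnon-8-ene-1,2,5-triol | C=C(C)CC[C@H](O)[C@H](C)C[C@H](O)CO | intermediate
8 | (2R,3S)-1-[(4S)-2-(4-methoxyphenyl)-1,3-dioxolan-4-yl]-2,6-dimethylhept-6-en-3-ol (both epimers at the acetal carbon) | C=C(C)CC[C@H](O)[C@H](C)C[C@H]1COC(c2ccc(OC)cc2)O1 | intermediate
9 | triisopropyl({(2R,3S)-1-[(4S)-2-(4-methoxyphenyl)-1,3-dioxolan-4-yl]-2,6-dimethylhept-6-en-3-yl}oxy)silane (both epimers at the acetal carbon) | C=C(C)CC[C@H](O[Si](C(C)C)(C(C)C)C(C)C)[C@H](C)C[C@H]1COC(c2ccc(OC)cc2)O1 | intermediate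
10 | (2S,4R,5S)-2-[(4-methoxybenzyl)oxy]-4,8-dimethyl-5-[(triisopropylsilyl)oxy]non-8-en-1-ol | C=C(C)CC[C@H](O[Si](C(C)C)(C(C)C)C(C)C)[C@H](C)C[C@H](OCc1ccc(OC)cc1)CO | intermediate
11 | (2S,4R,5S)-2-[(4-methoxybenzyl)oxy]-4,8-dimethyl-5-[(triisopropylsilyl)oxy]non-8-enal | C=C(C)CC[C@H](O[Si](C(C)C)(C(C)C)C(C)C)[C@H](C)C[C@H](OCc1ccc(OC)cc1)C=O | intermediate
12 | (allyloxy)(tert-butyl)dimethylsilane | C=CCO[Si](C)(C)C(C)(C)C | starting material
13 | (Z)-tert-butyldimethyl{[3-(tributylstannyl)prop-1-en-1-yl]oxy}silane | CCCC[Sn](CCCC)(CCCC)C/C=C\O[Si](C)(C)C(C)(C)C | intermediate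
14 | (5S,6R,8S,9R,10R)-10-[(tert-butyldimethylsilyl)oxy]-8-[(4-methoxybenzyl)oxy]-2,6-dimethyl-5-[(triisopropylsilyl)oxy]dodeca-1,11-dien-9-ol | C=C(C)CC[C@H](O[Si](C(C)C)(C(C)C)C(C)C)[C@H](C)C[C@H](OCc1ccc(OC)cc1)[C@@H](O)[C@H](O[Si](C)(C)C(C)(C)C)C=C | intermediate
15 | (5S,6R,8S,10R)-10-[(tert-butyldimethylsilyl)oxy]-8-[(4-methoxybenzyl)oxy]-2,6-dimethyl-5-[(triisopropylsilyl)oxy]dodeca-1,11-dien-9-one | C=C(C)CC[C@H](O[Si](C(C)C)(C(C)C)C(C)C)[C@H](C)C[C@H](OCc1ccc(OC)cc1)C(=O)[C@H](O[Si](C)(C)C(C)(C)C)C=C | intermediate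
16 | (5S,6R,8S,10R)-10-hydroxy-8-[(4-methoxybenzyl)oxy]-2,6-dimethyl-5-[(triisopropylsilyl)oxy]dodeca-1,11-dien-9-one | C=C(C)CC[C@H](O[Si](C(C)C)(C(C)C)C(C)C)[C@H](C)C[C@H](OCc1ccc(OC)cc1)C(=O)[C@H](O)C=C | intermediate
17 | ethyl 2-(diethoxyphosphoryl)acrylate | C=C(C(=O)OCC)P(=O)(OCC)OCC | starting material
18 | (4-methoxyphenyl)methanol | COc1ccc(CO)cc1 | starting material
19 | ethyl 2-(diethoxyphosphoryl)-3-[(4-methoxybenzyl)oxy]propanoate (racemic) | CCOC(=O)C(COCc1ccc(OC)cc1)P(=O)(OCC)OCC | intermediate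
20 | 2-(diethoxyphosphoryl)-3-[(4-methoxybenzyl)oxy]propanoic acid (racemic) | OC(=O)C(COCc1ccc(OC)cc1)P(=O)(OCC)OCC | intermediate
21 | (3R,5S,7R,8S)-5-[(4-methoxybenzyl)oxy]-7,11-dimethyl-4-oxo-8-[(triisopropylsilyl)oxy]dodeca-1,11-dien-3-yl 2-(diethoxyphosphoryl)-3-[(4-methoxybenzyl)oxy]propanoate (both epimers at the phosphonate carbon) | C=C(C)CC[C@H](O[Si](C(C)C)(C(C)C)C(C)C)[C@H](C)C[C@H](OCc1ccc(OC)cc1)C(=O)[C@H](OC(=O)C(COCc1ccc(OC)cc1)P(=O)(OCC)OCC)C=C | intermediate
22 | (5R)-3-{[(4-methoxybenzyl)oxy]methyl}-4-{(1S,3R,4S)-1-[(4-methoxybenzyl)oxy]-3,7-dimethyl-4-[(triisopropylsilyl)oxy]oct-7-en-1-yl}-5-vinylfuran-2(5H)-one | C=C[C@H]1OC(=O)C(COCc2ccc(OC)cc2)=C1[C@@H](OCc1ccc(OC)cc1)C[C@@H](C)[C@@H](O[Si](C(C)C)(C(C)C)C(C)C)CCC(C)=C | intermediate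
23 | (1S,4Z,6R,8S,10R)-8,13-bis[(4-methoxybenzyl)oxy]-1-[(triisopropylsilyl)oxy]germacra-4,7(11)-dien-12,6-olide | COc1ccc(CO[C@H]2C[C@@H](C)[C@@H](O[Si](C(C)C)(C(C)C)C(C)C)CC/C(C)=C\[C@H]3OC(=O)C(COCc4ccc(OC)cc4)=C23)cc1 | intermediate
24 | (1S,4Z,6R,8S,10R)-8,13-dihydroxy-1-[(triisopropylsilyl)oxy]germacra-4,7(11)-dien-12,6-olide | O[C@H]1C[C@@H](C)[C@@H](O[Si](C(C)C)(C(C)C)C(C)C)CC/C(C)=C\[C@H]2OC(=O)C(CO)=C12 | intermediate
25 | (1S,4Z,6R,8S,10R)-13-acetoxy-8-hydroxy-1-[(triisopropylsilyl)oxy]germacra-4,7(11)-dien-12,6-olide | O[C@H]1C[C@@H](C)[C@@H](O[Si](C(C)C)(C(C)C)C(C)C)CC/C(C)=C\[C@H]2OC(=O)C(COC(C)=O)=C12 | intermediate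
26 | (1S,4R,5S,6S,8S,10R)-13-acetoxy-4,5-epoxy-8-hydroxy-1-[(triisopropylsilyl)oxy]germacr-7(11)-en-12,6-olide | O[C@H]1C[C@@H](C)[C@@H](O[Si](C(C)C)(C(C)C)C(C)C)CC[C@@]2(C)O[C@H]2[C@H]2OC(=O)C(COC(C)=O)=C12 | intermediate
27 | (1S,4R,5S,6S,8S,10R)-13-acetoxy-4,5-epoxy-8-(methacryloyloxy)-1-[(triisopropylsilyl)oxy]germacr-7(11)-en-12,6-olide | C=C(C)C(=O)O[C@H]1C[C@@H](C)[C@@H](O[Si](C(C)C)(C(C)C)C(C)C)CC[C@@]2(C)O[C@H]2[C@H]2OC(=O)C(COC(C)=O)=C12 | intermediate
28 | (1S,4R,5S,6S,8S,10R)-13-acetoxy-4,5-epoxy-1-hydroxy-8-(methacryloyloxy)germacr-7(11)-en-12,6-olide | C=C(C)C(=O)O[C@H]1C[C@@H](C)[C@@H](O)CC[C@@]2(C)O[C@H]2[C@H]2OC(=O)C(COC(C)=O)=C12 | target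

Total step count: 21 (18 on the main line, 3 for the reagents 13 and 20).
Longest linear sequence: 18 steps from 1 (steps 1–7, 9–11 and 14–21).

Steps most likely to fail

Step 16 (key ring closure). At the dilution needed, cross-metathesis to oligomers may outrun the ten-membered closure, the ring may close to the E olefin, or the C6 vinyl group may migrate into conjugation with the butenolide before it is engaged. The fallback closes the carbocycle before the butenolide exists, so that the vinyl terminus is an ordinary allylic silyl ether. It sets out from 15, whose ring-closing metathesis (same ruthenium carbene, toluene, high dilution) should give (2R,3Z,7S,8R,10S)-2-[(tert-butyldimethylsilyl)oxy]-10-[(4-methoxybenzyl)oxy]-4,8-dimethyl-7-[(triisopropylsilyl)oxy]cyclodec-3-en-1-one F1. HF·pyridine then frees the α-ketol (2R,3Z,7S,8R,10S)-2-hydroxy-10-[(4-methoxybenzyl)oxy]-4,8-dimethyl-7-[(triisopropylsilyl)oxy]cyclodec-3-en-1-one F2. Esterification with 20 (EDC·HCl, DMAP) gives (1R,2Z,6S,7R,9S)-9-[(4-methoxybenzyl)oxy]-3,7-dimethyl-10-oxo-6-[(triisopropylsilyl)oxy]cyclodec-2-en-1-yl 2-(diethoxyphosphoryl)-3-[(4-methoxybenzyl)oxy]propanoate F3. The LiCl/i-Pr2NEt Horner–Wadsworth–Emmons closure then annulates the butenolide onto the preformed ring and comes back to the route at 23.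

Step 19 (epoxidation). The C8 hydroxyl may fail to deliver the vanadium peroxide, so that peripheral attack on the other olefin face competes and facial selectivity is lost, or the bishomoallylic delivery may simply be too slow. The fallback replaces substrate direction by reagent control: Shi epoxidation of 25 with KHSO5 and the L-fructose-derived ketone catalyst (K2CO3 buffer, MeCN/dimethoxymethane/H2O, 0 °C). The spiro transition-state model pairs this catalyst enantiomer with the olefin face syn to C8. It sets out from 25 and comes back to the route at 26 without any new compound (none F0).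

Step 11 (unmasking of the α-ketol). Once the silyl group is gone, the β,γ-unsaturated α-hydroxy ketone may isomerise (α-ketol shift, or migration of the vinyl group into conjugation with loss of the C6 configuration) before or during steps 14 and 15. The fallback never frees the α-ketol and sets out from 15. Oxa-Michael addition of 18 to ethyl acrylate gives ethyl 3-[(4-methoxybenzyl)oxy]propanoate F4. Its lithium enolate (LiN(i-Pr)2, THF, −78 °C) is added to the C7 ketone of 15 to give the aldol ethyl (4S,6R,7S)-3-{(1R)-1-[(tert-butyldimethylsilyl)oxy]prop-2-en-1-yl}-3-hydroxy-4-[(4-methoxybenzyl)oxy]-2-{[(4-methoxybenzyl)oxy]methyl}-6,10-dimethyl-7-[(triisopropylsilyl)oxy]undec-10-enoate F5. HF·pyridine removes the tert-butyldimethylsilyl group and the freed C6 hydroxyl lactonises to (5R)-4-hydroxy-3-{[(4-methoxybenzyl)oxy]methyl}-4-{(1S,3R,4S)-1-[(4-methoxybenzyl)oxy]-3,7-dimethyl-4-[(triisopropylsilyl)oxy]oct-7-en-1-yl}-5-vinyldihydrofuran-2(3H)-one F6. Dehydration of the tertiary alcohol towards the acidic C11 hydrogen (SOCl2, pyridine, 0 °C) then comes back to the route at 22.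

Further compounds
F1 | step 16 | (2R,3Z,7S,8R,10S)-2-[(tert-butyldimethylsilyl)oxy]-10-[(4-methoxybenzyl)oxy]-4,8-dimethyl-7-[(triisopropylsilyl)oxy]cyclodec-3-en-1-one | COc1ccc(CO[C@H]2C[C@@H](C)[C@@H](O[Si](C(C)C)(C(C)C)C(C)C)CC/C(C)=C\[C@@H](O[Si](C)(C)C(C)(C)C)C2=O)cc1
F2 | step 16 | (2R,3Z,7S,8R,10S)-2-hydroxy-10-[(4-methoxybenzyl)oxy]-4,8-dimethyl-7-[(triisopropylsilyl)oxy]cyclodec-3-en-1-one | COc1ccc(CO[C@H]2C[C@@H](C)[C@@H](O[Si](C(C)C)(C(C)C)C(C)C)CC/C(C)=C\[C@@H](O)C2=O)cc1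
F3 | step 16 | (1R,2Z,6S,7R,9S)-9-[(4-methoxybenzyl)oxy]-3,7-dimethyl-10-oxo-6-[(triisopropylsilyl)oxy]cyclodec-2-en-1-yl 2-(diethoxyphosphoryl)-3-[(4-methoxybenzyl)oxy]propanoate | COc1ccc(CO[C@H]2C[C@@H](C)[C@@H](O[Si](C(C)C)(C(C)C)C(C)C)CC/C(C)=C\[C@@H](OC(=O)C(COCc3ccc(OC)cc3)P(=O)(OCC)OCC)C2=O)cc1
F0 | step 19 | none | none
F4 | step 11 | ethyl 3-[(4-methoxybenzyl)oxy]propanoate | CCOC(=O)CCOCc1ccc(OC)cc1
F5 | step 11 | ethyl (4S,6R,7S)-3-{(1R)-1-[(tert-butyldimethylsilyl)oxy]prop-2-en-1-yl}-3-hydroxy-4-[(4-methoxybenzyl)oxy]-2-{[(4-methoxybenzyl)oxy]methyl}-6,10-dimethyl-7-[(triisopropylsilyl)oxy]undec-10-enoate (mixture at C2 and C3) | C=C(C)CC[C@H](O[Si](C(C)C)(C(C)C)C(C)C)[C@H](C)C[C@H](OCc1ccc(OC)cc1)C(O)(C(COCc1ccc(OC)cc1)C(=O)OCC)[C@H](O[Si](C)(C)C(C)(C)C)C=C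
F6 | step 11 | (5R)-4-hydroxy-3-{[(4-methoxybenzyl)oxy]methyl}-4-{(1S,3R,4S)-1-[(4-methoxybenzyl)oxy]-3,7-dimethyl-4-[(triisopropylsilyl)oxy]oct-7-en-1-yl}-5-vinyldihydrofuran-2(3H)-one (mixture at C3 and C4) | C=C[C@H]1OC(=O)C(COCc2ccc(OC)cc2)C1(O)[C@@H](OCc1ccc(OC)cc1)C[C@@H](C)[C@@H](O[Si](C(C)C)(C(C)C)C(C)C)CCC(C)=C
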